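**Plan**
- Retrosynthesis: the interflavan bond C4(upper)–C8(lower) is cut first (Friedel–Crafts), then ring C of the lower unit is cut at C3–C4 and O1–C8a in one stroke, then the upper ring C at C2–aryl.
- Enabling feature: in the lower ring C, O1–C2(aryl)–C3(O) is the enolate of an α-alkoxy aryl ketone (a 1,3-O,C-dinucleophile) and C4–C4a–C8a of ring A is an ortho-bromobenzyl bromide (a 1,3-dielectrophile). C8a lies meta to both ring-A oxygens, so it enters as C–Br and not through phenol chemistry.
- Forward: ring-A bromide 5 and ketone 10 are joined in one pot (C-benzylation, then copper-catalysed O-arylation) to the 4H-chromene 13. The 4-methoxybenzyl group, which carries the C3 oxygen through the enol-ether stage, is then removed to give flavan-3-one 14.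
- Stereochemistry: lower C2 and C3 (2R,3R, cis) come from asymmetric transfer hydrogenation of 14 with dynamic kinetic resolution. Upper C2 (S) comes from a palladium-catalysed asymmetric conjugate addition to a chromone. Upper C4 (R) comes from trans-selective capture of the flavan-4-yl cation, controlled by upper C2.
- End: union of the two flavan units and hydrogenolysis of eight benzyl ethers.

Key step: step 5

Assumption: the sense of induction of (R)-t-BuPyOx in step 9 is taken by analogy with its standard substrates; if it gave the antipodal centre, the mirror-image ligand would be used. In step 7, the enantiomer of the TsDPEN complex that furnishes (2R,3R)-15 is the one used.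

**Step 1**
Reactants: 1 1-bromo-3,5-bis(benzyloxy)benzene
Product: 3 2-bromo-4,6-bis(benzyloxy)benzaldehyde, via iminium salt 2 (not isolated)
Conditions: POCl3, DMF, 0 to 80 °C; then aq. NaOAc
Reagents that add atoms: N,N-dimethylformamide (CN(C)C=O); water (O)
Why: Vilsmeier–Haack formylation; the chloroiminium ion should attack para to one benzyloxy group and ortho to bromine rather than between the two benzyloxy groups, as is usual for 5-substituted resorcinol diethers, and the iminium salt is hydrolysed on work-up.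

**Step 2**
Reactants: 3 2-bromo-4,6-bis(benzyloxy)benzaldehyde
Product: 4 [2-bromo-4,6-bis(benzyloxy)phenyl]methanol
Conditions: NaBH4, THF/MeOH, 0 °C
Reagents that add atoms: none
Why: Borohydride reduction of an aryl aldehyde; the aryl bromide and the benzyl ethers are inert.

**Step 3**
Reactants: 4 [2-bromo-4,6-bis(benzyloxy)phenyl]methanol
Product: 5 2-bromo-4,6-bis(benzyloxy)benzyl bromide
Conditions: PBr3, CH2Cl2, 0 °C; used crude at once
Reagents that add atoms: phosphorus tribromide (BrP(Br)Br)
Why: Bromination of an electron-rich benzylic alcohol through its phosphite ester; the bromide is prone to self-alkylation and is therefore not stored.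

**Step 4**
Reactants: 6 5-bromo-1,2,3-tris(benzyloxy)benzene; 7 N-methoxy-2-[(4-methoxybenzyl)oxy]-N-methylacetamide
Product: 10 2-[(4-methoxybenzyl)oxy]-1-[3,4,5-tris(benzyloxy)phenyl]ethan-1-one, via aryllithium 8 (not isolated), via tetrahedral lithium adduct 9 (not isolated)
Conditions: n-BuLi, THF, −78 °C; then 7, −78 to 0 °C; aq. NH4Cl
Reagents that add atoms: none
Why: Bromine–lithium exchange followed by Weinreb ketone synthesis; the N,O-chelated tetrahedral adduct prevents a second addition.

**Step 5**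
Reactants: 10 2-[(4-methoxybenzyl)oxy]-1-[3,4,5-tris(benzyloxy)phenyl]ethan-1-one; 5 2-bromo-4,6-bis(benzyloxy)benzyl bromide
Product: 13 5,7-bis(benzyloxy)-3-[(4-methoxybenzyl)oxy]-2-[3,4,5-tris(benzyloxy)phenyl]-4H-chromene, via lithium enolate 11 (not isolated), via C-benzylated ketone 12 (not isolated)
Conditions: LiN(SiMe3)2, THF, −78 °C; then 5, −78 to 0 °C; then CuI (10 mol%), 1,10-phenanthroline (20 mol%), K3PO4, DMF, THF distilled off, 100 °C, one pot, degassed
Reagents that add atoms: none
Why: Proposed new method: the lithium enolate 11 is C-benzylated at C3 by the highly reactive ortho,para-dialkoxybenzyl bromide 5 (C3–C4 bond), and after the solvent switch the enolate of 12 is O-arylated at C8a through a monovalent copper enolate that adds oxidatively into the aryl C–Br bond and eliminates reductively (O1–C8a bond). The closest known reaction type is the copper-catalysed domino C-benzylation/O-arylation of 1,3-dicarbonyl compounds with 2-bromobenzyl bromides to 4H-chromenes, together with the copper-catalysed intramolecular O-arylation of simple ketone enolates to benzofurans; the extension is to a mono-ketone whose only extra activation is the α-alkoxy group. Ring C closes as a six-membered ring in a 6-exo sense at the ipso carbon C8a, with the enolate oxygen and C4 held cis on the C2=C3 bond after enolate equilibration. No stereocentre is formed, since C2 and C3 leave the step as the sp2 carbons of an enol ether. The step needs C- over O-benzylation, secured by the lithium counter-ion in THF at low temperature, and O- over C-arylation, secured because C-arylation would close a four-membered ring. Ring-A regiochemistry is unambiguous, because in 5 the carbon that becomes C8a carries the only aryl bromide and the carbon that becomes C4 the only benzylic halide.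

**Step 6**
Reactants: 13 5,7-bis(benzyloxy)-3-[(4-methoxybenzyl)oxy]-2-[3,4,5-tris(benzyloxy)phenyl]-4H-chromene
Product: 14 5,7-bis(benzyloxy)-2-[3,4,5-tris(benzyloxy)phenyl]chroman-3-one (racemic at C2)
Conditions: CF3CO2H, 1,3-dimethoxybenzene (5 equiv), CH2Cl2, −20 to 0 °C
Reagents that add atoms: none
Why: Acidolysis of the 4-methoxybenzyl enol ether; the 4-methoxybenzyl cation is trapped by 1,3-dimethoxybenzene in a Friedel–Crafts alkylation, and the freed C3 enol tautomerises to the ketone, with C2 formed racemic on purpose.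

**Step 7**
Reactants: 14 5,7-bis(benzyloxy)-2-[3,4,5-tris(benzyloxy)phenyl]chroman-3-one
Product: 15 (2R,3R)-5,7-bis(benzyloxy)-2-[3,4,5-tris(benzyloxy)phenyl]chroman-3-ol
Conditions: RuCl(TsDPEN)(p-cymene) (2 mol%, one enantiomer, of the sense that gives 15), HCO2H, Et3N (excess), DMF, 40 °C
Reagents that add atoms: none
Why: Asymmetric transfer hydrogenation with dynamic kinetic resolution; C2–H (α to the ketone, benzylic and α to oxygen) should epimerise through the enol under the amine, while the catalyst reduces the 2R ketone faster and delivers hydride to C3 on the face opposite the C2 aryl group, giving the 2,3-cis (2R,3R) alcohol.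

**Step 8**
Reactants: 16 7-hydroxy-4H-chromen-4-one
Product: 17 7-(benzyloxy)-4H-chromen-4-one
Conditions: BnBr, K2CO3, DMF, rt
Reagents that add atoms: benzyl bromide (BrCc1ccccc1)
Why: Williamson ether synthesis on the only acidic site, the 7-phenol.

**Step 9**
Reactants: 17 7-(benzyloxy)-4H-chromen-4-one; 18 [3,4-bis(benzyloxy)phenyl]boronic acid
Product: 19 (2S)-7-(benzyloxy)-2-[3,4-bis(benzyloxy)phenyl]chroman-4-one
Conditions: Pd(OCOCF3)2 (5 mol%), (R)-t-BuPyOx (6 mol%), NH4PF6, H2O, ClCH2CH2Cl, 60 °C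
Reagents that add atoms: none
Why: Asymmetric conjugate addition of an arylboronic acid to a chromone under divalent palladium with a pyridine–oxazoline ligand; the aryl–palladium species adds across C2=C3, the palladium enolate is protonated, and the ligand sets C2 (S).

**Step 10**
Reactants: 19 (2S)-7-(benzyloxy)-2-[3,4-bis(benzyloxy)phenyl]chroman-4-one
Product: 20 (2S,4S)-7-(benzyloxy)-2-[3,4-bis(benzyloxy)phenyl]chroman-4-ol
Conditions: NaBH4, THF/MeOH, 0 °C
Reagents that add atoms: none
Why: Borohydride reduction of the flavanone, expected to give mainly the 2,4-cis alcohol by axial hydride attack; C2 is untouched and the C4 configuration is erased in step 11, so the 4-epimer is equally usable.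

**Step 11**
Reactants: 20 (2S,4S)-7-(benzyloxy)-2-[3,4-bis(benzyloxy)phenyl]chroman-4-ol; 15 (2R,3R)-5,7-bis(benzyloxy)-2-[3,4,5-tris(benzyloxy)phenyl]chroman-3-ol (3 equiv)
Product: 21 (2R,3R)-5,7-bis(benzyloxy)-8-{(2S,4R)-7-(benzyloxy)-2-[3,4-bis(benzyloxy)phenyl]chroman-4-yl}-2-[3,4,5-tris(benzyloxy)phenyl]chroman-3-ol
Conditions: TMSOTf (0.2 equiv), CH2Cl2, −78 to −40 °C; slow addition of 20
Reagents that add atoms: none
Why: Friedel–Crafts alkylation with loss of water; ionisation of the 4-hydroxyl gives a benzylic cation stabilised by O1 (ortho) and the 7-benzyloxy group (para), and C8 of 15, the less hindered nucleophilic carbon of the phloroglucinol-type ring A, should attack axially, anti to the equatorial C2 aryl group, which sets upper C4 (R) in a 2,4-trans relation.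

**Step 12**
Reactants: 21 (2R,3R)-5,7-bis(benzyloxy)-8-{(2S,4R)-7-(benzyloxy)-2-[3,4-bis(benzyloxy)phenyl]chroman-4-yl}-2-[3,4,5-tris(benzyloxy)phenyl]chroman-3-ol
Product: 22 (2R,3R)-8-[(2S,4R)-2-(3,4-dihydroxyphenyl)-7-hydroxychroman-4-yl]-2-(3,4,5-trihydroxyphenyl)chroman-3,5,7-triol
Conditions: H2 (1 atm), Pd(OH)2/C, THF/MeOH/H2O, rt; work-up under argon
Reagents that add atoms: none
Why: Hydrogenolysis of eight benzyl ethers; the cyclic benzylic C2–O1 ethers and the diarylmethine C4–H are of the kind that survives these conditions in proanthocyanidin work, and no stereocentre is touched.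

**Compound list**
1 | 1-bromo-3,5-bis(benzyloxy)benzene | Brc1cc(OCc2ccccc2)cc(OCc2ccccc2)c1 | starting material
2 | N-{[2-bromo-4,6-bis(benzyloxy)phenyl]methylidene}-N-methylmethanaminium dichlorophosphate | C[N+](C)=Cc1c(Br)cc(OCc2ccccc2)cc1OCc1ccccc1.[O-]P(=O)(Cl)Cl | intermediate (not isolated)
3 | 2-bromo-4,6-bis(benzyloxy)benzaldehyde | O=Cc1c(Br)cc(OCc2ccccc2)cc1OCc1ccccc1 | intermediate
4 | [2-bromo-4,6-bis(benzyloxy)phenyl]methanol | OCc1c(Br)cc(OCc2ccccc2)cc1OCc1ccccc1 | intermediate
5 | 2-bromo-4,6-bis(benzyloxy)benzyl bromide | BrCc1c(Br)cc(OCc2ccccc2)cc1OCc1ccccc1 | intermediate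
6 | 5-bromo-1,2,3-tris(benzyloxy)benzene | Brc1cc(OCc2ccccc2)c(OCc2ccccc2)c(OCc2ccccc2)c1 | starting material
7 | N-methoxy-2-[(4-methoxybenzyl)oxy]-N-methylacetamide | CON(C)C(=O)COCc1ccc(OC)cc1 | starting material
8 | [3,4,5-tris(benzyloxy)phenyl]lithium | [Li]c1cc(OCc2ccccc2)c(OCc2ccccc2)c(OCc2ccccc2)c1 | intermediate (not isolated)
9 | lithium 1-[methoxy(methyl)amino]-2-[(4-methoxybenzyl)oxy]-1-[3,4,5-tris(benzyloxy)phenyl]ethan-1-olate | [Li+].[O-]C(COCc1ccc(OC)cc1)(N(C)OC)c1cc(OCc2ccccc2)c(OCc2ccccc2)c(OCc2ccccc2)c1 | intermediate (not isolated)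
10 | 2-[(4-methoxybenzyl)oxy]-1-[3,4,5-tris(benzyloxy)phenyl]ethan-1-one | COc1ccc(COCC(=O)c2cc(OCc3ccccc3)c(OCc3ccccc3)c(OCc3ccccc3)c2)cc1 | intermediate
11 | lithium (Z)-2-[(4-methoxybenzyl)oxy]-1-[3,4,5-tris(benzyloxy)phenyl]ethen-1-olate | [Li+].[O-]/C(=C\OCc1ccc(OC)cc1)c1cc(OCc2ccccc2)c(OCc2ccccc2)c(OCc2ccccc2)c1 | intermediate (not isolated)
12 | 3-[2-bromo-4,6-bis(benzyloxy)phenyl]-2-[(4-methoxybenzyl)oxy]-1-[3,4,5-tris(benzyloxy)phenyl]propan-1-one (racemic) | COc1ccc(COC(Cc2c(Br)cc(OCc3ccccc3)cc2OCc2ccccc2)C(=O)c2cc(OCc3ccccc3)c(OCc3ccccc3)c(OCc3ccccc3)c2)cc1 | intermediate (not isolated)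
13 | 5,7-bis(benzyloxy)-3-[(4-methoxybenzyl)oxy]-2-[3,4,5-tris(benzyloxy)phenyl]-4H-chromene | COc1ccc(COC2=C(c3cc(OCc4ccccc4)c(OCc4ccccc4)c(OCc4ccccc4)c3)Oc3cc(OCc4ccccc4)cc(OCc4ccccc4)c3C2)cc1 | intermediate
14 | 5,7-bis(benzyloxy)-2-[3,4,5-tris(benzyloxy)phenyl]chroman-3-one (racemic at C2) | O=C1Cc2c(OCc3ccccc3)cc(OCc3ccccc3)cc2OC1c1cc(OCc2ccccc2)c(OCc2ccccc2)c(OCc2ccccc2)c1 | intermediate
15 | (2R,3R)-5,7-bis(benzyloxy)-2-[3,4,5-tris(benzyloxy)phenyl]chroman-3-ol (2,3-cis) | O[C@@H]1Cc2c(OCc3ccccc3)cc(OCc3ccccc3)cc2O[C@@H]1c1cc(OCc2ccccc2)c(OCc2ccccc2)c(OCc2ccccc2)c1 | intermediate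
16 | 7-hydroxy-4H-chromen-4-one | O=c1ccoc2cc(O)ccc12 | starting material
17 | 7-(benzyloxy)-4H-chromen-4-one | O=c1ccoc2cc(OCc3ccccc3)ccc12 | intermediate
18 | [3,4-bis(benzyloxy)phenyl]boronic acid | OB(O)c1ccc(OCc2ccccc2)c(OCc2ccccc2)c1 | starting material
19 | (2S)-7-(benzyloxy)-2-[3,4-bis(benzyloxy)phenyl]chroman-4-one | O=C1C[C@@H](c2ccc(OCc3ccccc3)c(OCc3ccccc3)c2)Oc2cc(OCc3ccccc3)ccc12 | intermediate
20 | (2S,4S)-7-(benzyloxy)-2-[3,4-bis(benzyloxy)phenyl]chroman-4-ol (2,4-cis) | O[C@H]1C[C@@H](c2ccc(OCc3ccccc3)c(OCc3ccccc3)c2)Oc2cc(OCc3ccccc3)ccc12 | intermediate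
21 | (2R,3R)-5,7-bis(benzyloxy)-8-{(2S,4R)-7-(benzyloxy)-2-[3,4-bis(benzyloxy)phenyl]chroman-4-yl}-2-[3,4,5-tris(benzyloxy)phenyl]chroman-3-ol | O(Cc1ccccc1)c1ccc2c(c1)O[C@H](c1ccc(OCc3ccccc3)c(OCc3ccccc3)c1)C[C@H]2c1c(OCc3ccccc3)cc(OCc3ccccc3)c2c1O[C@H](c1cc(OCc3ccccc3)c(OCc3ccccc3)c(OCc3ccccc3)c1)[C@H](O)C2 | intermediate
22 | (2R,3R)-8-[(2S,4R)-2-(3,4-dihydroxyphenyl)-7-hydroxychroman-4-yl]-2-(3,4,5-trihydroxyphenyl)chroman-3,5,7-triol | Oc1ccc2c(c1)O[C@H](c1ccc(O)c(O)c1)C[C@H]2c1c(O)cc(O)c2c1O[C@H](c1cc(O)c(O)c(O)c1)[C@H](O)C2 | target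

**Step count**
Total: 12 steps. Longest linear sequence: 8 steps (steps 1, 2, 3, 5, 6, 7, 11, 12).

**Steps most likely to fail**

Step 5 (Proposed new method). The O-arylation of a mono-ketone enolate may be too slow, so that protodebromination, enolate oxidation or a second benzylation take over. The fallback rests on well-established reactions and sets out from 10 and 5. The lithium enolate alkylation is run alone and the ketone 12 is isolated. NaBH4 reduction gives the bromo alcohol F1 as a diastereomer mixture. Intramolecular Ullmann-type etherification of the benzylic hydroxyl (CuI, 3,4,7,8-tetramethyl-1,10-phenanthroline, Cs2CO3, toluene, 110 °C) closes ring C through O1–C8a to the 3-(4-methoxybenzyloxy)flavan F2. Acidolysis (CF3CO2H, 1,3-dimethoxybenzene) gives the racemic flavan-3-ol F3, and Dess–Martin periodinane oxidises it to ketone 14, where the route is rejoined. The relative configuration of F1 to F3 does not matter, because both centres are reset in step 7.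

Step 7. Epimerisation of C2 may be slow compared with reduction, so that the dynamic resolution is lost, or the catalyst may discriminate the two ketone enantiomers poorly. The fallback sets out from 14. LiBH(s-Bu)3 (THF, −78 °C) reduces the racemic ketone from the face opposite the C2 aryl group to the racemic cis alcohol, that is 15 together with its enantiomer F4. This mixture is used in step 11 with enantiopure 20, which then acts as the resolving partner. The diastereomeric dimer F5 is separated from 21 by chromatography, and the route is rejoined at 21.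

Step 11. The cation may be captured by ring A of a second molecule of electrophile (oligomerisation), attack may occur at C6 instead of C8, 2,4-trans selectivity may be incomplete, or the cation may lose a proton to the flav-3-ene. The fallback is a protecting-group-free condensation under thermodynamic control and sets out from 19 and 15. Hydrogenolysis of 19 (H2, Pd/C, EtOAc) gives (S)-butin F6, and NaBH4 reduces it to the free flavan-4-ol F7. Hydrogenolysis of 15 gives (−)-epigallocatechin F8. F7 and an excess of F8 are condensed in dilute aqueous HCl at room temperature, where the benzylic cation of F7, stabilised as a quinone methide by the 7-hydroxyl, is captured reversibly by C8 of F8. This comes back to the route at 22.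

**Further compounds**
F1 | step 5 | 3-[2-bromo-4,6-bis(benzyloxy)phenyl]-2-[(4-methoxybenzyl)oxy]-1-[3,4,5-tris(benzyloxy)phenyl]propan-1-ol (diastereomer mixture, racemic) | COc1ccc(COC(Cc2c(Br)cc(OCc3ccccc3)cc2OCc2ccccc2)C(O)c2cc(OCc3ccccc3)c(OCc3ccccc3)c(OCc3ccccc3)c2)cc1
F2 | step 5 | 5,7-bis(benzyloxy)-3-[(4-methoxybenzyl)oxy]-2-[3,4,5-tris(benzyloxy)phenyl]chroman (diastereomer mixture, racemic) | COc1ccc(COC2Cc3c(OCc4ccccc4)cc(OCc4ccccc4)cc3OC2c2cc(OCc3ccccc3)c(OCc3ccccc3)c(OCc3ccccc3)c2)cc1
F3 | step 5 | 5,7-bis(benzyloxy)-2-[3,4,5-tris(benzyloxy)phenyl]chroman-3-ol (diastereomer mixture, racemic) | OC1Cc2c(OCc3ccccc3)cc(OCc3ccccc3)cc2OC1c1cc(OCc2ccccc2)c(OCc2ccccc2)c(OCc2ccccc2)c1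
F4 | step 7 | (2S,3S)-5,7-bis(benzyloxy)-2-[3,4,5-tris(benzyloxy)phenyl]chroman-3-ol (enantiomer of 15) | O[C@H]1Cc2c(OCc3ccccc3)cc(OCc3ccccc3)cc2O[C@H]1c1cc(OCc2ccccc2)c(OCc2ccccc2)c(OCc2ccccc2)c1
F5 | step 7 | (2S,3S)-5,7-bis(benzyloxy)-8-{(2S,4R)-7-(benzyloxy)-2-[3,4-bis(benzyloxy)phenyl]chroman-4-yl}-2-[3,4,5-tris(benzyloxy)phenyl]chroman-3-ol | O(Cc1ccccc1)c1ccc2c(c1)O[C@H](c1ccc(OCc3ccccc3)c(OCc3ccccc3)c1)C[C@H]2c1c(OCc3ccccc3)cc(OCc3ccccc3)c2c1O[C@@H](c1cc(OCc3ccccc3)c(OCc3ccccc3)c(OCc3ccccc3)c1)[C@@H](O)C2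
F6 | step 11 | (2S)-2-(3,4-dihydroxyphenyl)-7-hydroxychroman-4-one ((S)-butin) | O=C1C[C@@H](c2ccc(O)c(O)c2)Oc2cc(O)ccc12
F7 | step 11 | (2S,4S)-2-(3,4-dihydroxyphenyl)chroman-4,7-diol | O[C@H]1C[C@@H](c2ccc(O)c(O)c2)Oc2cc(O)ccc12
F8 | step 11 | (2R,3R)-2-(3,4,5-trihydroxyphenyl)chroman-3,5,7-triol ((−)-epigallocatechin) | O[C@@H]1Cc2c(O)cc(O)cc2O[C@@H]1c1cc(O)c(O)c(O)c1
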